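**Assumption:** dihydrobenzofuran numbering is used throughout (O1, C2 aryl, C3 CH2OH, C4 flavonol, C7 OH). The target SMILES is read as the trans (2R,3S) isomer.

## Retrosynthetic overview
1. The target comes from debenzylation of its 7,4'-dibenzyl ether. The flavonol pyranone (ring C, formed last) is cut at C2–C3 and O1–C2 into a ring A α-alkoxy ketone and an aroyl donor on C4 of the dihydrobenzofuran.
2. The aroyl donor is a δ-lactone tying C4–C(=O) to the C3–CH2O arm. It comes from hydroxyl-directed C4–H carbonylation of the 3-hydroxymethyl dihydrobenzofuran (new step).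
3. The trans-dihydrobenzofuran ester comes from oxidative ring contraction (1,2-aryl shift, C4 to C3) of a (2R)-flavanone. C2 controls C3.
4. The (2R)-flavanone comes from enantioselective conjugate addition of a guaiacyl boronic acid to 8-benzyloxychromone, both arenes from catechol. Ring A comes from resorcinol by ortho-lithiation/acylation and then meta C–H borylation/oxidation.
5. Ring order: chromone pyranone, contracted to the dihydrofuran, then the temporary δ-lactone, then the flavonol pyranone.

## Route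

Step 1
Reactants: 1 catechol
Product: 2 guaiacol (2-methoxyphenol)
Conditions: MeI (1.0 equiv), K2CO3 (1.0 equiv), acetone, reflux
Reagents that add atoms: iodomethane CI
Why: Williamson ether synthesis with one equivalent of MeI, the monoether being separated from catechol and veratrole by base extraction and distillation.

Step 2
Reactants: 2 guaiacol
Product: 3 4-bromo-2-methoxyphenol
Conditions: NBS (1.0 equiv), MeCN, 0 °C
Reagents that add atoms: N-bromosuccinimide O=C1CCC(=O)N1Br
Why: Electrophilic aromatic bromination in which the free OH, the strongest donor, directs to its open para position.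

Step 3
Reactants: 3 4-bromo-2-methoxyphenol
Product: 4 1-(benzyloxy)-4-bromo-2-methoxybenzene
Conditions: BnBr, K2CO3, DMF, rt
Reagents that add atoms: benzyl bromide BrCc1ccccc1
Why: Williamson ether synthesis giving a benzyl ether that survives acid, trivalent iodine, hydride and amide base and leaves by hydrogenolysis at the end.

Step 4
Reactants: 4 1-(benzyloxy)-4-bromo-2-methoxybenzene
Product: 6 [4-(benzyloxy)-3-methoxyphenyl]boronic acid, via aryllithium 5 (not isolated)
Conditions: n-BuLi, THF, −78 °C; B(OiPr)3, −78 °C to rt; 1 M aq HCl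
Reagents that add atoms: triisopropyl borate CC(C)OB(OC(C)C)OC(C)C; water O
Why: Bromine–lithium exchange followed by electrophilic borylation and hydrolysis, which at −78 °C is faster than any benzylic deprotonation.

Step 5
Reactants: 1 catechol
Product: 7 1,2-bis(methoxymethoxy)benzene
Conditions: NaH (2.2 equiv), MOMCl (2.2 equiv), DMF, 0 °C to rt
Reagents that add atoms: chloromethyl methyl ether COCCl
Why: O-alkylation of both phenoxides gives MOM acetals that protect the ring and serve as strong ortho-metalation directors.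

Step 6
Reactants: 7 1,2-bis(methoxymethoxy)benzene; 8 N-methoxy-N-methylacetamide
Product: 10 1-[2,3-bis(methoxymethoxy)phenyl]ethan-1-one, via aryllithium 9 (not isolated)
Conditions: n-BuLi (1.1 equiv), THF, 0 °C; 8, −78 °C to rt; H2O
Reagents that add atoms: none
Why: Directed ortho-metalation next to an OMOM group followed by Weinreb ketone synthesis, whose chelated adduct prevents over-addition.

Step 7
Reactants: 10 1-[2,3-bis(methoxymethoxy)phenyl]ethan-1-one
Product: 12 8-hydroxy-4H-chromen-4-one, via enaminone 11 (not isolated)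
Conditions: Me2NCH(OMe)2, toluene, 110 °C; concentrate; 3 M aq HCl, MeOH, 40 °C
Reagents that add atoms: N,N-dimethylformamide dimethyl acetal COC(OC)N(C)C
Why: Enaminone chromone synthesis, in which condensation adds the C2 carbon and acid then removes both MOM groups so the ortho phenol closes the pyranone by addition–elimination of dimethylamine.

Step 8
Reactants: 12 8-hydroxy-4H-chromen-4-one
Product: 13 8-(benzyloxy)-4H-chromen-4-one
Conditions: BnBr, K2CO3, DMF, rt
Reagents that add atoms: benzyl bromide BrCc1ccccc1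
Why: Williamson ether synthesis under a base too mild to open the chromone, masking the phenol that would otherwise be oxidised in step 10.

Step 9
Reactants: 13 8-(benzyloxy)-4H-chromen-4-one; 6 [4-(benzyloxy)-3-methoxyphenyl]boronic acid
Product: 14 (2R)-8-(benzyloxy)-2-[4-(benzyloxy)-3-methoxyphenyl]-2,3-dihydro-4H-chromen-4-one
Conditions: Pd(OCOCF3)2 (5 mol%), (S)-4-tert-butyl-2-(pyridin-2-yl)-4,5-dihydrooxazole (6 mol%), NH4PF6 (30 mol%), H2O (5 equiv), 6 (2 equiv), ClCH2CH2Cl, 60 °C; recrystallise
Reagents that add atoms: none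
Why: Enantioselective palladium-catalysed conjugate addition of an arylboronic acid (Hayashi–Miyaura-type 1,4-addition, base-free so the flavanone does not ring-open), in which the tert-butyl oxazoline blocks one enone face and aryl transfer sets C2 as R, the sense found for cyclic enones with this ligand antipode and to be checked by CD.

Step 10
Reactants: 14 (2R)-flavanone
Product: 16 methyl (2R,3R)-7-(benzyloxy)-2-[4-(benzyloxy)-3-methoxyphenyl]-2,3-dihydro-1-benzofuran-3-carboxylate, via enol ether 15 (not isolated)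
Conditions: PhI(OAc)2 (1.2 equiv), HC(OMe)3, conc. H2SO4 (cat.), rt; aq NaHCO3
Reagents that add atoms: trimethyl orthoformate COC(OC)OC; water O
Why: Oxidative ring contraction of a flavanone by trivalent iodine (a 1,2-aryl shift), in which PhI(OAc)2 attacks C3 of enol ether 15 anti to the C2 aryl group, methanol adds at C4, and the fused-benzene carbon C4a migrates from C4 to C3 anti-periplanar to departing PhI, so the untouched C2 centre dictates the trans (3R) ester, which is also the thermodynamic epimer.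

Step 11
Reactants: 16 trans ester
Product: 17 {(2R,3S)-7-(benzyloxy)-2-[4-(benzyloxy)-3-methoxyphenyl]-2,3-dihydro-1-benzofuran-3-yl}methanol
Conditions: LiAlH4, THF, 0 °C; Fieser work-up
Reagents that add atoms: none
Why: Hydride reduction of the ester at 0 °C outruns β-elimination of the ring phenoxide, and the geometry at C3 is unchanged (the descriptor becomes S only through CIP priorities).

Step 12
Reactants: 17 primary alcohol
Product: 18 tricyclic δ-lactone: (2R,3S)-7-(benzyloxy)-2-[4-(benzyloxy)-3-methoxyphenyl]-2,3-dihydrobenzofuran bridged C3-CH2-O-C(=O)-C4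
Conditions: Pd(OAc)2 (10 mol%), Boc-L-Leu-OH (20 mol%), AgOAc (3 equiv), Li2CO3 (2 equiv), CO (1 atm), ClCH2CH2Cl, 100 °C
Reagents that add atoms: carbon monoxide [C-]#[O+]
Why: Proposed new method: the closest known reaction type is hydroxyl-directed ortho C–H carbonylative lactonisation with divalent palladium and a mono-N-protected amino acid ligand, shown essentially on tertiary phenethyl alcohols that cannot be oxidised and not on a primary alcohol or a stereodefined 2-aryl-2,3-dihydrobenzofuran; here the five-membered ring holds the Pd alkoxide of 17 over C4–H, the only free position ortho to C3a, so carboxylate-assisted concerted metalation–deprotonation gives a six-membered palladacycle, CO (which also occupies the site needed for β-hydride elimination of the alkoxide) inserts into the Pd–aryl bond, C–O reductive elimination closes the δ-lactone, and AgOAc returns zerovalent palladium to the divalent state, with no stereocentre touched.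

Step 13
Reactants: 19 resorcinol
Product: 20 1,3-bis(methoxymethoxy)benzene
Conditions: NaH (2.2 equiv), MOMCl (2.2 equiv), DMF, 0 °C to rt
Reagents that add atoms: chloromethyl methyl ether COCCl
Why: O-alkylation gives MOM acetals that direct lithiation to C2, carry no arene C–H to compete in step 16, and fall off in the acid cyclisation of step 17.

Step 14
Reactants: 21 methyl glycolate
Product: 22 methyl 2-(methoxymethoxy)acetate
Conditions: MOMCl, i-Pr2NEt, CH2Cl2, 0 °C to rt
Reagents that add atoms: chloromethyl methyl ether COCCl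
Why: MOM acetal formation under amine base avoids self-condensation of the hydroxy ester and masks the future flavonol 3-OH.

Step 15
Reactants: 20 1,3-bis(methoxymethoxy)benzene; 22 methyl 2-(methoxymethoxy)acetate
Product: 24 1-[2,6-bis(methoxymethoxy)phenyl]-2-(methoxymethoxy)ethan-1-one, via aryllithium 23 (not isolated)
Conditions: n-BuLi, THF, 0 °C to rt; cannulate into 22 (1.5 equiv), THF, −78 °C; H2O
Reagents that add atoms: none
Why: Directed ortho-metalation between the two OMOM groups and inverse-addition acylation by the ester, where the α-alkoxy-chelated adduct and the doubly ortho-substituted ketone stop a second addition.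

Step 16
Reactants: 24 aryl ketone
Product: 26 1-[4-hydroxy-2,6-bis(methoxymethoxy)phenyl]-2-(methoxymethoxy)ethan-1-one, via pinacol boronate 25 (not isolated)
Conditions: [Ir(OMe)(cod)]2 (1.5 mol%), 4,4'-di-tert-butyl-2,2'-bipyridine (3 mol%), B2pin2 (0.6 equiv), THF, 80 °C; then NaBO3·4H2O (3 equiv), THF/H2O, rt
Reagents that add atoms: sodium perborate [Na+].[O-]OB=O; bis(pinacolato)diboron CC1(C)OB(OC1(C)C)B1OC(C)(C)C(C)(C)O1 (its atoms stay only in 25)
Why: Sterically controlled iridium-catalysed C–H borylation reaches only the C–H with no ortho substituent (para to the acyl group), and one-pot perborate oxidation turns C–B into the future 7-OH.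

Step 17
Reactants: 26 ring A ketone; 18 δ-lactone
Product: 28 2-{(2R,3S)-7-(benzyloxy)-2-[4-(benzyloxy)-3-methoxyphenyl]-3-(hydroxymethyl)-2,3-dihydro-1-benzofuran-4-yl}-3,5,7-trihydroxy-4H-chromen-4-one, via 1,3-diketone 27 (not isolated)
Conditions: 26 (1.2 equiv), LiN(SiMe3)2 (3.6 equiv), THF, −78 to −10 °C; 18, −10 °C to rt; then 3 M aq HCl, MeOH/THF, 50 °C
Reagents that add atoms: none
Why: Crossed Claisen condensation of the phenoxide-enolate dianion with the lactone, driven by deprotonation of the diketone and releasing the CH2OH arm, followed by acid that removes the three MOM groups and cyclodehydrates to the aromatic pyranone as in the closing stage of Baker–Venkataraman flavone syntheses.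

Step 18
Reactants: 28 dibenzyl ether
Product: 29 2-[(2R,3S)-7-hydroxy-2-(4-hydroxy-3-methoxyphenyl)-3-(hydroxymethyl)-2,3-dihydro-1-benzofuran-4-yl]-3,5,7-trihydroxy-4H-chromen-4-one (target)
Conditions: H2 (1 atm), 10% Pd/C, EtOAc/MeOH, rt, stop at 2 equiv uptake
Reagents that add atoms: none
Why: Hydrogenolysis of the two aryl benzyl ethers is much faster than cleavage of the cyclic benzylic C2–O bond or reduction of the flavonol, so both stereocentres persist.

## Compound list
1 | catechol | Oc1ccccc1O | starting material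
2 | guaiacol | COc1ccccc1O | intermediate
3 | 4-bromo-2-methoxyphenol | COc1cc(Br)ccc1O | intermediate
4 | 1-(benzyloxy)-4-bromo-2-methoxybenzene | COc1cc(Br)ccc1OCc1ccccc1 | intermediate
5 | [4-(benzyloxy)-3-methoxyphenyl]lithium | COc1cc([Li])ccc1OCc1ccccc1 | intermediate
6 | [4-(benzyloxy)-3-methoxyphenyl]boronic acid | COc1cc(B(O)O)ccc1OCc1ccccc1 | intermediate
7 | 1,2-bis(methoxymethoxy)benzene | COCOc1ccccc1OCOC | intermediate
8 | N-methoxy-N-methylacetamide | CC(=O)N(C)OC | starting material
9 | [2,3-bis(methoxymethoxy)phenyl]lithium | COCOc1cccc([Li])c1OCOC | intermediate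
10 | 1-[2,3-bis(methoxymethoxy)phenyl]ethan-1-one | CC(=O)c1cccc(OCOC)c1OCOC | intermediate
11 | (E)-1-[2,3-bis(methoxymethoxy)phenyl]-3-(dimethylamino)prop-2-en-1-one | CN(C)/C=C/C(=O)c1cccc(OCOC)c1OCOC | intermediate
12 | 8-hydroxy-4H-chromen-4-one | O=c1ccoc2c(O)cccc12 | intermediate
13 | 8-(benzyloxy)-4H-chromen-4-one | O=c1ccoc2c(OCc3ccccc3)cccc12 | intermediate
14 | (2R)-8-(benzyloxy)-2-[4-(benzyloxy)-3-methoxyphenyl]-2,3-dihydro-4H-chromen-4-one | COc1cc([C@@H]2Oc3c(OCc4ccccc4)cccc3C(=O)C2)ccc1OCc1ccccc1 | intermediate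
15 | (2R)-8-(benzyloxy)-2-[4-(benzyloxy)-3-methoxyphenyl]-4-methoxy-2H-chromene | COc1cc([C@@H]2Oc3c(OCc4ccccc4)cccc3C(OC)=C2)ccc1OCc1ccccc1 | intermediate
16 | methyl (2R,3R)-7-(benzyloxy)-2-[4-(benzyloxy)-3-methoxyphenyl]-2,3-dihydro-1-benzofuran-3-carboxylate (trans) | COc1cc([C@@H]2Oc3c(OCc4ccccc4)cccc3[C@H]2C(=O)OC)ccc1OCc1ccccc1 | intermediate
17 | {(2R,3S)-7-(benzyloxy)-2-[4-(benzyloxy)-3-methoxyphenyl]-2,3-dihydro-1-benzofuran-3-yl}methanol (trans) | COc1cc([C@@H]2Oc3c(OCc4ccccc4)cccc3[C@H]2CO)ccc1OCc1ccccc1 | intermediate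
18 | tricyclic δ-lactone, (2R,3S) in dihydrobenzofuran numbering, C3-CH2-O-C(=O)-C4 bridge (a furo[4,3,2-de]isochromenone) | COc1cc([C@@H]2Oc3c(OCc4ccccc4)ccc4c3[C@H]2COC4=O)ccc1OCc1ccccc1 | intermediate
19 | resorcinol | Oc1cccc(O)c1 | starting material
20 | 1,3-bis(methoxymethoxy)benzene | COCOc1cccc(OCOC)c1 | intermediate
21 | methyl glycolate | COC(=O)CO | starting material
22 | methyl 2-(methoxymethoxy)acetate | COCOCC(=O)OC | intermediate
23 | [2,6-bis(methoxymethoxy)phenyl]lithium | COCOc1cccc(OCOC)c1[Li] | intermediate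
24 | 1-[2,6-bis(methoxymethoxy)phenyl]-2-(methoxymethoxy)ethan-1-one | COCOCC(=O)c1c(OCOC)cccc1OCOC | intermediate
25 | 1-[2,6-bis(methoxymethoxy)-4-(4,4,5,5-tetramethyl-1,3,2-dioxaborolan-2-yl)phenyl]-2-(methoxymethoxy)ethan-1-one | COCOCC(=O)c1c(OCOC)cc(B2OC(C)(C)C(C)(C)O2)cc1OCOC | intermediate
26 | 1-[4-hydroxy-2,6-bis(methoxymethoxy)phenyl]-2-(methoxymethoxy)ethan-1-one | COCOCC(=O)c1c(OCOC)cc(O)cc1OCOC | intermediate
27 | 1-{(2R,3S)-7-(benzyloxy)-2-[4-(benzyloxy)-3-methoxyphenyl]-3-(hydroxymethyl)-2,3-dihydro-1-benzofuran-4-yl}-3-[4-hydroxy-2,6-bis(methoxymethoxy)phenyl]-2-(methoxymethoxy)propane-1,3-dione (chain C2 enolisable, unassigned) | COc1cc([C@@H]2Oc3c(OCc4ccccc4)ccc(C(=O)C(OCOC)C(=O)c4c(OCOC)cc(O)cc4OCOC)c3[C@H]2CO)ccc1OCc1ccccc1 | intermediate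
28 | 2-{(2R,3S)-7-(benzyloxy)-2-[4-(benzyloxy)-3-methoxyphenyl]-3-(hydroxymethyl)-2,3-dihydro-1-benzofuran-4-yl}-3,5,7-trihydroxy-4H-chromen-4-one | COc1cc([C@@H]2Oc3c(OCc4ccccc4)ccc(-c4oc5cc(O)cc(O)c5c(=O)c4O)c3[C@H]2CO)ccc1OCc1ccccc1 | intermediate
29 | 2-[(2R,3S)-7-hydroxy-2-(4-hydroxy-3-methoxyphenyl)-3-(hydroxymethyl)-2,3-dihydro-1-benzofuran-4-yl]-3,5,7-trihydroxy-4H-chromen-4-one | COc1cc([C@@H]2Oc3c(O)ccc(-c4oc5cc(O)cc(O)c5c(=O)c4O)c3[C@H]2CO)ccc1O | target

## Step count and risks
Total step count: 18.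
Longest linear sequence: 10 (steps 5, 6, 7, 8, 9, 10, 11, 12, 17, 18, from catechol).

**Step 12 (the new step).**
- Risk: divalent palladium may oxidise the primary alcohol, and turnover may be low.
- The fallback uses known chemistry, sets out from 16 and returns at 18.
- The ester is cleaved with Me3SnOH (ClCH2CH2Cl, 80 °C) to the (2R,3R)-carboxylic acid F1.
- Carboxylate-directed C4–H olefination follows (Pd(OAc)2, Ac-Ile-OH, KHCO3, O2, methyl acrylate, t-AmylOH, 85 °C). This reaction is established on 7-alkoxy-2-aryl-2,3-dihydrobenzofuran-3-carboxylic acids and gives the C4 acrylate acid F2.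
- Lemieux–Johnson cleavage (OsO4 cat., NaIO4, 2,6-lutidine, dioxane/H2O) gives the 4-formyl acid F3.
- LiAlH4 (THF, 0 °C) reduces both carbonyl groups to the 3,4-bis(hydroxymethyl) diol F4.
- MnO2 (CH2Cl2, rt) oxidises only the benzylic alcohol and carries the resulting lactol on to lactone 18.

**Step 10.**
- Risk: dehydrogenation to the flavone, migration of the electron-rich C2 aryl group towards isoflavone products, or loss of ee in acid.
- The fallback leaves the oxidative manifold for a Wolff ring contraction. It sets out from 14 and returns at 16.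
- The kinetic enolate (LiN(SiMe3)2, THF, −78 °C) is acylated with CF3CO2CH2CF3 to the 3-trifluoroacetyl flavanone F5.
- Detrifluoroacetylative diazo transfer (MsN3, Et3N, MeCN) gives the 3-diazo flavanone F6.
- Irradiation (350 nm, MeOH) expels nitrogen with a 1,2-shift of C4a to the ring-contracted ketene F7.
- The ketene adds methanol, with protonation anti to the aryl group, to give mainly the cis ester F8.
- DBU (toluene, rt) equilibrates C3 to the trans ester 16.

**Step 17.**
- Risk: the lactone may be a sluggish and reversible acyl donor, the released alkoxide may undo the Claisen step, and the free CH2OH may compete for the aroyl carbonyl in acid.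
- The fallback replaces the lactone by an irreversible, chelating acyl donor with the alcohol capped. It sets out from 18 (with 26) and returns at 28.
- MeNH(OMe)·HCl/AlMe3 (CH2Cl2, 0 °C to rt) opens the lactone to the hydroxy Weinreb amide F9.
- TBSCl/imidazole (DMF) gives the silyl ether F10.
- The dianion of 26 (LiN(SiMe3)2, THF) adds to F10 to give the silylated 1,3-diketone F11.
- 3 M aq HCl in MeOH/THF (50 °C) then removes the MOM and silyl groups and cyclodehydrates to 28.

Further compounds
F1 | step 12 | (2R,3R)-7-(benzyloxy)-2-[4-(benzyloxy)-3-methoxyphenyl]-2,3-dihydro-1-benzofuran-3-carboxylic acid | COc1cc([C@@H]2Oc3c(OCc4ccccc4)cccc3[C@H]2C(=O)O)ccc1OCc1ccccc1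
F2 | step 12 | (2R,3R)-7-(benzyloxy)-2-[4-(benzyloxy)-3-methoxyphenyl]-4-[(E)-3-methoxy-3-oxoprop-1-en-1-yl]-2,3-dihydro-1-benzofuran-3-carboxylic acid | COc1cc([C@@H]2Oc3c(OCc4ccccc4)ccc(/C=C/C(=O)OC)c3[C@H]2C(=O)O)ccc1OCc1ccccc1
F3 | step 12 | (2R,3R)-7-(benzyloxy)-2-[4-(benzyloxy)-3-methoxyphenyl]-4-formyl-2,3-dihydro-1-benzofuran-3-carboxylic acid | COc1cc([C@@H]2Oc3c(OCc4ccccc4)ccc(C=O)c3[C@H]2C(=O)O)ccc1OCc1ccccc1
F4 | step 12 | {(2R,3S)-7-(benzyloxy)-2-[4-(benzyloxy)-3-methoxyphenyl]-2,3-dihydro-1-benzofuran-3,4-diyl}dimethanol | COc1cc([C@@H]2Oc3c(OCc4ccccc4)ccc(CO)c3[C@H]2CO)ccc1OCc1ccccc1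
F5 | step 10 | (2R)-8-(benzyloxy)-2-[4-(benzyloxy)-3-methoxyphenyl]-3-(trifluoroacetyl)-2,3-dihydro-4H-chromen-4-one (C3 enolisable, unassigned) | COc1cc([C@@H]2Oc3c(OCc4ccccc4)cccc3C(=O)C2C(=O)C(F)(F)F)ccc1OCc1ccccc1
F6 | step 10 | (2S)-8-(benzyloxy)-2-[4-(benzyloxy)-3-methoxyphenyl]-3-diazo-2,3-dihydro-4H-chromen-4-one (same geometry as 14, descriptor changed by priorities) | COc1cc([C@@H]2Oc3c(OCc4ccccc4)cccc3C(=O)C2=[N+]=[N-])ccc1OCc1ccccc1
F7 | step 10 | (2S)-[7-(benzyloxy)-2-[4-(benzyloxy)-3-methoxyphenyl]-1-benzofuran-3(2H)-ylidene]methanone (ketene) | COc1cc([C@@H]2Oc3c(OCc4ccccc4)cccc3C2=C=O)ccc1OCc1ccccc1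
F8 | step 10 | methyl (2R,3S)-7-(benzyloxy)-2-[4-(benzyloxy)-3-methoxyphenyl]-2,3-dihydro-1-benzofuran-3-carboxylate (cis) | COc1cc([C@@H]2Oc3c(OCc4ccccc4)cccc3[C@@H]2C(=O)OC)ccc1OCc1ccccc1
F9 | step 17 | (2R,3S)-7-(benzyloxy)-2-[4-(benzyloxy)-3-methoxyphenyl]-3-(hydroxymethyl)-N-methoxy-N-methyl-2,3-dihydro-1-benzofuran-4-carboxamide | COc1cc([C@@H]2Oc3c(OCc4ccccc4)ccc(C(=O)N(C)OC)c3[C@H]2CO)ccc1OCc1ccccc1
F10 | step 17 | (2R,3S)-7-(benzyloxy)-2-[4-(benzyloxy)-3-methoxyphenyl]-3-{[(tert-butyldimethylsilyl)oxy]methyl}-N-methoxy-N-methyl-2,3-dihydro-1-benzofuran-4-carboxamide | COc1cc([C@@H]2Oc3c(OCc4ccccc4)ccc(C(=O)N(C)OC)c3[C@H]2CO[Si](C)(C)C(C)(C)C)ccc1OCc1ccccc1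
F11 | step 17 | O-tert-butyldimethylsilyl ether of diketone 27 at the C3 hydroxymethyl group | COc1cc([C@@H]2Oc3c(OCc4ccccc4)ccc(C(=O)C(OCOC)C(=O)c4c(OCOC)cc(O)cc4OCOC)c3[C@H]2CO[Si](C)(C)C(C)(C)C)ccc1OCc1ccccc1
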